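**Retrosynthetic overview**
1. Numbering (daucane): C1 = quaternary ring-fusion carbon with methyl C15; C2, C3 = ring CH2; C4 = isopropyl carbinol; C5 = ring-fusion CH; C6 = benzoyloxy carbon; C7; C8(Me)=C9; C10 = angeloyloxy carbon; α = face of H-5, β = face of C15.
2. Esters last (C6 benzoate, then C10 angelate). C6–OH comes from hydroxyl-directed reduction of a C6 ketone; C10–OH and C8=C9 come from SmI2 opening of the 9α,10α-epoxide of a dauca-7,9-dien-6-one.
3. Seven-membered ring second: C9=C10 by ring-closing metathesis of a cyclopentane carrying an E-propenyl group on C1 and an isoprenyl carbinol chain on C5; the isopropyl group is added to a C4 cyclopentanone.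
4. Five-membered ring first: C3–C4 by intramolecular hydroacylation, directly after a Claisen rearrangement that makes C1–C5 from an allyl vinyl ether joining a C7 dienol and a C3 acrolein acetal through oxygen only.
5. Enabling feature: in the five-membered ring the carbonyl-level C4 sits on C5 and the C2–C3 unit sits on quaternary C1, so C4(HO)–C5–C1–C2=C3 is a 4-pentenal. That is what a Claisen rearrangement delivers and what monovalent rhodium closes to a cyclopentanone; one carbinol centre controls all other stereocentres.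

Key step: step 6

Remark: 2-(bromomethyl)buta-1,3-diene (step 8) is taken as purchasable (otherwise from 3-methyl-3-sulfolene by N-bromosuccinimide bromination and thermal loss of SO2); C6 of 14 and 15 is drawn as the chelation-controlled epimer, and the other epimer converges in step 10.

**Route**

Step 1
Reactants: 1 pent-3-yn-2-one
Product: 2 (R)-pent-3-yn-2-ol
Conditions: RuCl[(R,R)-TsDPEN](p-cymene) (1 mol %), iPrOH, 25 °C
Reagents that add atoms: none
Why: Noyori asymmetric transfer hydrogenation of an alkynyl methyl ketone, in which the (R,R)-diamine catalyst is expected to give the (R)-propargylic alcohol, the single centre from which every other stereocentre is derived.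

Step 2
Reactants: 2 (R)-pent-3-yn-2-ol
Product: 4 (2R,3Z)-4-iodopent-3-en-2-ol, via cyclic alkenylaluminate 3 (not isolated)
Conditions: NaAlH2(OCH2CH2OCH3)2, THF, 0 to 25 °C; then EtOAc, I2, −78 °C
Reagents that add atoms: iodine, II
Why: Hydroxyl-directed trans-hydroalumination of a propargylic alcohol puts aluminium on the distal alkyne carbon in a five-membered chelate, and iodinolysis with retention should give the Z-vinyl iodide (iodine cis to the carbinol carbon) without touching the stereocentre.

Step 3
Reactants: 4 (2R,3Z)-4-iodopent-3-en-2-ol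
Product: 5 (2R,3Z)-4-methylhexa-3,5-dien-2-ol
Conditions: Pd(PPh3)4 (5 mol %), CuI (10 mol %), DMF, 25 °C
Reagents that add atoms: tributyl(vinyl)stannane, C=C[Sn](CCCC)(CCCC)CCCC
Why: Stille coupling of a vinyl iodide proceeds with retention of alkene geometry and tolerates the free hydroxyl, so the vinyl group should end cis to the carbinol carbon.

Step 4
Reactants: 6 3,3-diethoxyprop-1-yne
Product: 8 (E)-3,3-diethoxy-1-iodoprop-1-ene, via alkenylzirconocene chloride 7 (not isolated)
Conditions: Cp2Zr(H)Cl, THF, 25 °C; then I2, 0 °C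
Reagents that add atoms: iodine, II
Why: Hydrozirconation with the Schwartz reagent is a syn addition with zirconium on the terminal carbon, and iodinolysis with retention should give the E-vinyl iodide.

Step 5
Reactants: 5 (2R,3Z)-4-methylhexa-3,5-dien-2-ol; 8 (E)-3,3-diethoxy-1-iodoprop-1-ene
Product: 9 (2R,3Z)-2-{[(1E)-3,3-diethoxyprop-1-en-1-yl]oxy}-4-methylhexa-3,5-diene
Conditions: CuI (10 mol %), 3,4,7,8-tetramethyl-1,10-phenanthroline (20 mol %), Cs2CO3, toluene, 80 °C
Reagents that add atoms: none
Why: Ullmann-type copper-catalysed C–O coupling of an alcohol with a vinyl iodide should form the allyl vinyl ether with retention of the E-enol ether geometry, and at 80 °C the rearrangement that builds a quaternary carbon is still slow enough for the ether to be isolated.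

Step 6
Reactants: 9 (2R,3Z)-2-{[(1E)-3,3-diethoxyprop-1-en-1-yl]oxy}-4-methylhexa-3,5-diene
Product: 11 (2S,3R)-2-(diethoxymethyl)-3-methyl-3-[(1E)-prop-1-en-1-yl]cyclopentan-1-one, via Claisen aldehyde 10 (not isolated)
Conditions: ClCH2CH2Cl, 120 °C (sealed tube); then [Rh(nbd)(dppe)]BF4 (5 mol %, activated with H2), 25 °C
Reagents that add atoms: none
Why: Heating 9 triggers a Claisen rearrangement through a chair transition state with the carbinol methyl group equatorial, so the configuration of that carbon is transferred to the new C1–C5 bond (quaternary C1 from the Z-trisubstituted alkene, C5 from the E-enol ether) and the old carbinol carbon becomes an E-propenyl group. The 4-pentenal 10 is then taken up by cationic monovalent rhodium: oxidative addition into the aldehyde C–H bond, insertion of the terminal vinyl group to a six-membered acyl–alkyl rhodacycle and reductive elimination form C3–C4 (closest known type: rhodium-catalysed intramolecular hydroacylation of 4-pentenals, also run in tandem with Claisen rearrangements of allyl vinyl ethers). The only ring closed is the cyclopentanone, in a formal 5-endo hydroacylation mode fixed by the metallacycle. The ring closure creates no stereocentre; C1 and C5 are set by the sigmatropic step and should be preserved because the rhodium step is neutral and runs at 25 °C. The step needs site selectivity between the two alkenyl groups on C1, which is secured because the unhindered terminal vinyl group inserts much faster than the 1,2-disubstituted propenyl group, and the gem-disubstitution at C1 favours cyclisation over decarbonylation.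

Step 7
Reactants: 11 (2S,3R)-2-(diethoxymethyl)-3-methyl-3-[(1E)-prop-1-en-1-yl]cyclopentan-1-one
Product: 12 (1R,2R,3R)-2-(diethoxymethyl)-3-methyl-1-(propan-2-yl)-3-[(1E)-prop-1-en-1-yl]cyclopentan-1-ol
Conditions: CeCl3, iPrMgCl, THF, −78 to 0 °C
Reagents that add atoms: isopropylmagnesium chloride, CC(C)[Mg]Cl
Why: Organocerium 1,2-addition suppresses enolisation of the α-branched ketone, and attack from the face opposite to the diethoxymethyl group on the neighbouring C5 should place the new hydroxyl cis to that group, which is the C4 configuration of the target.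

Step 8
Reactants: 12 (1R,2R,3R)-2-(diethoxymethyl)-3-methyl-1-(propan-2-yl)-3-[(1E)-prop-1-en-1-yl]cyclopentan-1-ol
Product: 14 (1R,2S,3R)-2-[(1S)-1-hydroxy-3-methylidenepent-4-en-1-yl]-3-methyl-1-(propan-2-yl)-3-[(1E)-prop-1-en-1-yl]cyclopentan-1-ol, via hydroxy aldehyde 13 (not isolated)
Conditions: 0.5 M HCl, THF, 0 to 25 °C; then In powder, 2-(bromomethyl)buta-1,3-diene, 25 °C
Reagents that add atoms: water, O; 2-(bromomethyl)buta-1,3-diene, C=CC(=C)CBr
Why: Aqueous acid unmasks the aldehyde and an indium-mediated Barbier allylation (isoprenylation) runs in the same aqueous medium without protection of the tertiary alcohol; chelation of indium between the C4 hydroxyl and the aldehyde should favour the 1,3-anti diol drawn.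

Step 9
Reactants: 14 (1R,2S,3R)-2-[(1S)-1-hydroxy-3-methylidenepent-4-en-1-yl]-3-methyl-1-(propan-2-yl)-3-[(1E)-prop-1-en-1-yl]cyclopentan-1-ol
Product: 15 dauca-8(14),9-diene-4β,6α-diol (trans-fused, 5α-H)
Conditions: second-generation Grubbs catalyst (5 mol %), toluene, 80 °C
Reagents that add atoms: none
Why: Ring-closing metathesis in which the ruthenium carbene loads on the monosubstituted vinyl end of the diene and can then close only onto the propenyl group, which should give the seven-membered ring with the cis C9=C10 bond and release propene.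

Step 10
Reactants: 15 dauca-8(14),9-diene-4β,6α-diol
Product: 17 4β-hydroxydauca-7,9-dien-6-one, via exo-methylene ketone 16 (not isolated)
Conditions: Dess–Martin periodinane, NaHCO3, CH2Cl2, 0 °C; then Et3N, 25 °C
Reagents that add atoms: none
Why: Dess–Martin oxidation affects only the secondary alcohol, and mild base should move the exocyclic double bond through the doubly activated C7 position into conjugation to give the linearly conjugated dienone as the thermodynamic isomer.

Step 11
Reactants: 17 4β-hydroxydauca-7,9-dien-6-one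
Product: 18 9α,10α-epoxy-4β-hydroxydauc-7-en-6-one
Conditions: mCPBA, NaHCO3, CH2Cl2, 0 °C
Reagents that add atoms: 3-chloroperbenzoic acid, OOC(=O)c1cccc(Cl)c1
Why: Peracid epoxidation should occur at the electron-richer γ,δ-double bond of the dienone and from the face opposite to the pseudo-axial methyl group on the adjacent quaternary C1, which sets the C10–O bond α.

Step 12
Reactants: 18 9α,10α-epoxy-4β-hydroxydauc-7-en-6-one
Product: 19 4β,10α-dihydroxydauc-8-en-6-one
Conditions: SmI2 (2.2 equiv), MeOH, THF, −78 °C
Reagents that add atoms: none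
Why: SmI2 reduction of a γ,δ-epoxy enone (electron transfer to the enone, cleavage of the C9–O bond, kinetic protonation of the samarium dienolate at C7) should give the δ-hydroxy β,γ-enone, that is the C10 alcohol with its configuration intact and the C8=C9 double bond.

Step 13
Reactants: 19 4β,10α-dihydroxydauc-8-en-6-one
Product: 20 dauc-8-ene-4β,6α,10α-triol
Conditions: Me4NBH(OAc)3, AcOH–MeCN, −30 °C
Reagents that add atoms: none
Why: Evans–Saksena reduction, in which the triacetoxyborohydride exchanges onto the C4 hydroxyl and delivers hydride intramolecularly to the β-face of the C6 ketone, should give the 1,3-anti diol (C6–OH α).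

Step 14
Reactants: 20 dauc-8-ene-4β,6α,10α-triol
Product: 21 6α-benzoyloxydauc-8-ene-4β,10α-diol
Conditions: BzCl (1.1 equiv), pyridine, CH2Cl2, −20 °C
Reagents that add atoms: benzoyl chloride, O=C(Cl)c1ccccc1
Why: Site-selective acylation of the least hindered hydroxyl, since C10–OH is neopentylic (next to quaternary C1) and C4–OH is tertiary, so one equivalent of benzoyl chloride at low temperature should esterify C6–OH only.

Step 15
Reactants: 21 6α-benzoyloxydauc-8-ene-4β,10α-diol
Product: 22 10α-angeloyloxy-6α-benzoyloxydauc-8-en-4β-ol (target)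
Conditions: angelic acid, 2,4,6-trichlorobenzoyl chloride, Et3N, toluene, 25 °C; then 21, 80 °C
Reagents that add atoms: angelic acid ((Z)-2-methylbut-2-enoic acid), C/C=C(/C)C(=O)O
Why: Yamaguchi-type esterification through the mixed 2,4,6-trichlorobenzoic anhydride, run without a nucleophilic catalyst, should acylate the hindered allylic C10 hydroxyl without isomerising the Z-angelate to the tiglate and leaves the tertiary C4 hydroxyl free.

**Compound list**
1 | pent-3-yn-2-one | CC#CC(C)=O | starting material
2 | (R)-pent-3-yn-2-ol | C[C@@H](O)C#CC | intermediate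
3 | sodium (5R)-2,2-bis(2-methoxyethoxy)-3,5-dimethyl-2,5-dihydro-1,2-oxaluminol-2-uide (cyclic alkenylaluminate) | C[C@@H]1C=C(C)[Al-](OCCOC)(OCCOC)O1.[Na+] | intermediate
4 | (2R,3Z)-4-iodopent-3-en-2-ol | C[C@@H](O)/C=C(/C)I | intermediate
5 | (2R,3Z)-4-methylhexa-3,5-dien-2-ol | C[C@@H](O)/C=C(/C)C=C | intermediate
6 | 3,3-diethoxyprop-1-yne | C#CC(OCC)OCC | starting material
7 | (E)-(3,3-diethoxyprop-1-en-1-yl)zirconocene chloride | CCOC(OCC)/C=C/[Zr](Cl)(C1C=CC=C1)C1C=CC=C1 | intermediate
8 | (E)-3,3-diethoxy-1-iodoprop-1-ene | CCOC(OCC)/C=C/I | intermediate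
9 | (2R,3Z)-2-{[(1E)-3,3-diethoxyprop-1-en-1-yl]oxy}-4-methylhexa-3,5-diene | C[C@@H](O/C=C/C(OCC)OCC)/C=C(/C)C=C | intermediate
10 | (2R,3R,4E)-2-(diethoxymethyl)-3-ethenyl-3-methylhex-4-enal | CCOC(OCC)[C@@H](C=O)[C@](/C=C/C)(C)C=C | intermediate
11 | (2S,3R)-2-(diethoxymethyl)-3-methyl-3-[(1E)-prop-1-en-1-yl]cyclopentan-1-one | CCOC(OCC)[C@@H]1[C@](/C=C/C)(C)CCC1=O | intermediate
12 | (1R,2R,3R)-2-(diethoxymethyl)-3-methyl-1-(propan-2-yl)-3-[(1E)-prop-1-en-1-yl]cyclopentan-1-ol | CCOC(OCC)[C@@H]1[C@](/C=C/C)(C)CC[C@@]1(O)C(C)C | intermediate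
13 | (1R,2R,5R)-2-hydroxy-5-methyl-2-(propan-2-yl)-5-[(1E)-prop-1-en-1-yl]cyclopentane-1-carbaldehyde | O=C[C@@H]1[C@](/C=C/C)(C)CC[C@@]1(O)C(C)C | intermediate
14 | (1R,2S,3R)-2-[(1S)-1-hydroxy-3-methylidenepent-4-en-1-yl]-3-methyl-1-(propan-2-yl)-3-[(1E)-prop-1-en-1-yl]cyclopentan-1-ol | C=CC(=C)C[C@H](O)[C@@H]1[C@](/C=C/C)(C)CC[C@@]1(O)C(C)C | intermediate
15 | dauca-8(14),9-diene-4β,6α-diol | C1=CC(=C)C[C@H](O)[C@@H]2[C@]1(C)CC[C@@]2(O)C(C)C | intermediate
16 | 4β-hydroxydauca-8(14),9-dien-6-one | C1=CC(=C)CC(=O)[C@@H]2[C@]1(C)CC[C@@]2(O)C(C)C | intermediate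
17 | 4β-hydroxydauca-7,9-dien-6-one | C1=CC(C)=CC(=O)[C@@H]2[C@]1(C)CC[C@@]2(O)C(C)C | intermediate
18 | 9α,10α-epoxy-4β-hydroxydauc-7-en-6-one | O3[C@@H]1[C@H]3C(C)=CC(=O)[C@@H]2[C@]1(C)CC[C@@]2(O)C(C)C | intermediate
19 | 4β,10α-dihydroxydauc-8-en-6-one | O[C@@H]1C=C(C)CC(=O)[C@@H]2[C@]1(C)CC[C@@]2(O)C(C)C | intermediate
20 | dauc-8-ene-4β,6α,10α-triol | O[C@@H]1C=C(C)C[C@H](O)[C@@H]2[C@]1(C)CC[C@@]2(O)C(C)C | intermediate
21 | 6α-benzoyloxydauc-8-ene-4β,10α-diol | O[C@@H]1C=C(C)C[C@H](OC(=O)c3ccccc3)[C@@H]2[C@]1(C)CC[C@@]2(O)C(C)C | intermediate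
22 | 10α-angeloyloxy-6α-benzoyloxydauc-8-en-4β-ol | C/C=C(/C)C(=O)O[C@@H]1C=C(C)C[C@H](OC(=O)c2ccccc2)[C@@H]2[C@]1(C)CC[C@@]2(O)C(C)C | target

**Step count**
Total: 15 steps. Longest linear sequence: 14 steps (steps 1–3 and 5–15; step 4 is a one-step branch).

**Steps most likely to fail, with fallbacks**

Step 6. The acyl–rhodium hydride may lose CO (decarbonylation), insert into the propenyl group or shift double bonds, and in the thermal part a sigmatropic hydrogen shift of the Z-dienyl ether may compete with the rearrangement. Fallback (C3–C4 closed by a samarium Barbier reaction instead): setting out from 9, heating alone (ClCH2CH2Cl, 120 °C) gives aldehyde 10, which is isolated. iPrMgCl with CeCl3 adds to the aldehyde to give (6E)-4-(diethoxymethyl)-5-ethenyl-2,5-dimethyloct-6-en-3-ol F1 (carbinol epimers). 9-Borabicyclo[3.3.1]nonane followed by NaOH/H2O2 hydroborates only the terminal vinyl group and gives (6E)-4-(diethoxymethyl)-5-(2-hydroxyethyl)-2,5-dimethyloct-6-en-3-ol F2. I2, PPh3 and imidazole convert the primary hydroxyl into the iodide (6E)-4-(diethoxymethyl)-5-(2-iodoethyl)-2,5-dimethyloct-6-en-3-ol F3, and Dess–Martin oxidation gives (6E)-4-(diethoxymethyl)-5-(2-iodoethyl)-2,5-dimethyloct-6-en-3-one F4. SmI2 with HMPA in THF then closes the ring by attack of the alkylsamarium on the isopropyl ketone from the face away from the diethoxymethyl group, which returns to the route at 12.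

Step 9. The metathesis may close through the 1,1-disubstituted alkene to a six-membered ring, or the diene may oligomerise. Fallback (chain without a diene, unsaturation introduced later): setting out from 12, acid hydrolysis gives aldehyde 13, isolated this time. (2-Methylbut-3-en-1-yl)magnesium bromide adds to give (1R,2S,3R)-2-[(1S)-1-hydroxy-3-methylpent-4-en-1-yl]-3-methyl-1-(propan-2-yl)-3-[(1E)-prop-1-en-1-yl]cyclopentan-1-ol F5 (C8 epimers). Dess–Martin oxidation gives the ketone (1R,2R,3R)-1-hydroxy-2-(3-methylpent-4-enoyl)-3-methyl-1-(propan-2-yl)-3-[(1E)-prop-1-en-1-yl]cyclopentane F6, which has a single terminal alkene. Ring-closing metathesis with the second-generation Grubbs catalyst gives 4β-hydroxydauc-9-en-6-one F7 (C8 epimers). Dehydrogenation with 2-iodoxybenzoic acid in DMSO at 70 °C introduces the C7=C8 double bond and removes the C8 centre, which returns to the route at 17.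

Step 14. Benzoyl chloride may not distinguish the two secondary hydroxyls (acylation at C10 or double acylation). Fallback (order of the last three operations changed so that no selection is needed): setting out from 19, the only secondary hydroxyl is angeloylated under the conditions of step 15 to give 10α-angeloyloxy-4β-hydroxydauc-8-en-6-one F8. Me4NBH(OAc)3 then reduces the C6 ketone under direction of the C4 hydroxyl to give 10α-angeloyloxydauc-8-ene-4β,6α-diol F9. Benzoyl chloride, pyridine and 4-dimethylaminopyridine then acylate the one remaining secondary hydroxyl, which arrives at 22.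

**Further compounds**
F1 | step 6 | (6E)-4-(diethoxymethyl)-5-ethenyl-2,5-dimethyloct-6-en-3-ol | CCOC(OCC)[C@@H](C(O)C(C)C)[C@](/C=C/C)(C)C=C
F2 | step 6 | (6E)-4-(diethoxymethyl)-5-(2-hydroxyethyl)-2,5-dimethyloct-6-en-3-ol | CCOC(OCC)[C@@H](C(O)C(C)C)[C@](/C=C/C)(C)CCO
F3 | step 6 | (6E)-4-(diethoxymethyl)-5-(2-iodoethyl)-2,5-dimethyloct-6-en-3-ol | CCOC(OCC)[C@@H](C(O)C(C)C)[C@](/C=C/C)(C)CCI
F4 | step 6 | (6E)-4-(diethoxymethyl)-5-(2-iodoethyl)-2,5-dimethyloct-6-en-3-one | CCOC(OCC)[C@@H](C(=O)C(C)C)[C@](/C=C/C)(C)CCI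
F5 | step 9 | (1R,2S,3R)-2-[(1S)-1-hydroxy-3-methylpent-4-en-1-yl]-3-methyl-1-(propan-2-yl)-3-[(1E)-prop-1-en-1-yl]cyclopentan-1-ol | C=CC(C)C[C@H](O)[C@@H]1[C@](/C=C/C)(C)CC[C@@]1(O)C(C)C
F6 | step 9 | (1R,2R,3R)-1-hydroxy-2-(3-methylpent-4-enoyl)-3-methyl-1-(propan-2-yl)-3-[(1E)-prop-1-en-1-yl]cyclopentane | C=CC(C)CC(=O)[C@@H]1[C@](/C=C/C)(C)CC[C@@]1(O)C(C)C
F7 | step 9 | 4β-hydroxydauc-9-en-6-one | C1=CC(C)CC(=O)[C@@H]2[C@]1(C)CC[C@@]2(O)C(C)C
F8 | step 14 | 10α-angeloyloxy-4β-hydroxydauc-8-en-6-one | C/C=C(/C)C(=O)O[C@@H]1C=C(C)CC(=O)[C@@H]2[C@]1(C)CC[C@@]2(O)C(C)C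
F9 | step 14 | 10α-angeloyloxydauc-8-ene-4β,6α-diol | C/C=C(/C)C(=O)O[C@@H]1C=C(C)C[C@H](O)[C@@H]2[C@]1(C)CC[C@@]2(O)C(C)C
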